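**Assumption:** the target has no stereocentre (it is an achiral flavone), so no stereocontrol is needed; it is delivered as the free hydrogen sulfate drawn.

## Retrosynthetic overview

1. Target 11 ⇐ tetra-O-benzyl flavone 6-sulfate salt 9 (hydrogenolysis, H+ exchange); the sulfate is already in place.
2. 9 ⇐ chromone 6 + aryl bromide 7: the C2–C1' bond comes from a C2-zincated chromone (a β-acylvinyl anion, i.e. a homoenolate-type d3 donor at the carbon that is the acceptor of the enone) and the aryl electrophile.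
3. 6 ⇐ acetophenone sulfate 4 + one carbon (DMF-DMA): the pyranone ring is closed on the intact A ring.
4. 4 ⇐ 2 by Elbs persulfate oxidation, which installs the C6–O–SO3− group directly; it is then carried through unprotected.
5. 2 ⇐ phloroacetophenone 1. Ring order: A ring bought, C ring formed in step 3, B ring joined in step 4.

## Route

Step 1
Reactants: 1 2',4',6'-trihydroxyacetophenone
Product: 2 1-[2,4-bis(benzyloxy)-6-hydroxyphenyl]ethan-1-one
Conditions: BnBr (2.1 eq), K2CO3 (2.2 eq), DMF, 0 °C → rt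
Reagents that add atoms: benzyl bromide, BrCc1ccccc1
Why: Williamson etherification in which the 4-OH and one ortho OH are alkylated while the OH hydrogen-bonded to the acetyl C=O stays free.

Step 2
Reactants: 2 1-[2,4-bis(benzyloxy)-6-hydroxyphenyl]ethan-1-one
Product: 4 tetrabutylammonium 3-acetyl-2,6-bis(benzyloxy)-4-hydroxyphenyl sulfate, via potassium aryl sulfate 3 (not isolated)
Conditions: K2S2O8 (1.1 eq), aq KOH, pyridine, 10–20 °C, 24 h; pH 7, Et2O wash (recovers 2); Bu4NHSO4, CH2Cl2 extraction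
Reagents that add atoms: potassium peroxodisulfate, [K+].[K+].[O-]S(=O)(=O)OOS(=O)(=O)[O-]; tetrabutylammonium hydrogen sulfate, CCCC[N+](CCCC)(CCCC)CCCC.OS(=O)(=O)[O-]
Why: Elbs persulfate oxidation, in which the phenoxide attacks a peroxide oxygen through its only free para carbon to give the aryl sulfate, which is kept here as a lipophilic ion pair instead of being hydrolysed.

Step 3
Reactants: 4 tetrabutylammonium 3-acetyl-2,6-bis(benzyloxy)-4-hydroxyphenyl sulfate
Product: 6 tetrabutylammonium 5,7-bis(benzyloxy)-4-oxo-4H-chromen-6-yl sulfate, via enaminone 5 (not isolated)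
Conditions: DMF-DMA (3 eq), toluene, 95 °C; evaporate; AcOH, 70 °C
Reagents that add atoms: N,N-dimethylformamide dimethyl acetal, COC(OC)N(C)C
Why: Enaminone chromone synthesis, in which the methyl ketone condenses with the amide acetal and the ortho phenol then adds (oxa-Michael) with loss of Me2NH; AcOH cannot protonate the ArOSO3− anion, so the sulfate should survive.

Step 4
Reactants: 6 tetrabutylammonium 5,7-bis(benzyloxy)-4-oxo-4H-chromen-6-yl sulfate; 7 4-bromo-1,2-bis(benzyloxy)benzene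
Product: 9 tetrabutylammonium 5,7-bis(benzyloxy)-2-[3,4-bis(benzyloxy)phenyl]-4-oxo-4H-chromen-6-yl sulfate, via 2-chlorozincio chromone 8 (not isolated)
Conditions: TMPZnCl·LiCl (1.3 eq, no added Lewis acid), THF, 25 °C, 1 h; then 7 (1.2 eq), Pd(OAc)2 (3 mol%), SPhos (6 mol%), 50 °C; aq NH4Cl, CH2Cl2
Reagents that add atoms: none
Why: Directed C–H zincation removes the most acidic C2–H (α to the ring oxygen) to give a β-acylvinyl zinc species, a polarity-reversed donor at the normally electrophilic C2, which joins the electrophilic aryl bromide by Negishi cross-coupling; the sulfate monoester anion has no acidic hydrogen and is inert to the hindered zinc amide.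

Step 5
Reactants: 9 tetrabutylammonium 5,7-bis(benzyloxy)-2-[3,4-bis(benzyloxy)phenyl]-4-oxo-4H-chromen-6-yl sulfate
Product: 11 2-(3,4-dihydroxyphenyl)-5,7-dihydroxy-4-oxo-4H-chromen-6-yl hydrogen sulfate, via tetrabutylammonium salt 10 (not isolated)
Conditions: H2 (1 atm), 10% Pd/C, THF–MeOH, rt; filter; Dowex 50W (H+ form), MeOH–H2O, 0 °C; lyophilise cold
Reagents that add atoms: none
Why: Catalytic hydrogenolysis cleaves the four benzyl aryl ethers while the aryl sulfate and the conjugated pyranone C2=C3 are untouched under these mild conditions, and cation exchange gives the free acid (keep cold, or store as the sodium salt).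

## Compound list

1 | 2',4',6'-trihydroxyacetophenone | CC(=O)c1c(O)cc(O)cc1O | starting material
2 | 1-[2,4-bis(benzyloxy)-6-hydroxyphenyl]ethan-1-one | CC(=O)c1c(O)cc(OCc2ccccc2)cc1OCc1ccccc1 | intermediate
3 | potassium 3-acetyl-2,6-bis(benzyloxy)-4-hydroxyphenyl sulfate | CC(=O)c1c(O)cc(OCc2ccccc2)c(OS(=O)(=O)[O-])c1OCc1ccccc1.[K+] | intermediate
4 | tetrabutylammonium 3-acetyl-2,6-bis(benzyloxy)-4-hydroxyphenyl sulfate | CC(=O)c1c(O)cc(OCc2ccccc2)c(OS(=O)(=O)[O-])c1OCc1ccccc1.CCCC[N+](CCCC)(CCCC)CCCC | intermediate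
5 | tetrabutylammonium 2,6-bis(benzyloxy)-3-[(2E)-3-(dimethylamino)prop-2-enoyl]-4-hydroxyphenyl sulfate | CN(C)/C=C/C(=O)c1c(O)cc(OCc2ccccc2)c(OS(=O)(=O)[O-])c1OCc1ccccc1.CCCC[N+](CCCC)(CCCC)CCCC | intermediate
6 | tetrabutylammonium 5,7-bis(benzyloxy)-4-oxo-4H-chromen-6-yl sulfate | O=c1ccoc2cc(OCc3ccccc3)c(OS(=O)(=O)[O-])c(OCc3ccccc3)c12.CCCC[N+](CCCC)(CCCC)CCCC | intermediate
7 | 4-bromo-1,2-bis(benzyloxy)benzene | Brc1ccc(OCc2ccccc2)c(OCc2ccccc2)c1 | starting material
8 | tetrabutylammonium 5,7-bis(benzyloxy)-2-(chlorozincio)-4-oxo-4H-chromen-6-yl sulfate | Cl[Zn]c1cc(=O)c2c(OCc3ccccc3)c(OS(=O)(=O)[O-])c(OCc3ccccc3)cc2o1.CCCC[N+](CCCC)(CCCC)CCCC | intermediate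
9 | tetrabutylammonium 5,7-bis(benzyloxy)-2-[3,4-bis(benzyloxy)phenyl]-4-oxo-4H-chromen-6-yl sulfate | O=c1cc(-c2ccc(OCc3ccccc3)c(OCc3ccccc3)c2)oc2cc(OCc3ccccc3)c(OS(=O)(=O)[O-])c(OCc3ccccc3)c12.CCCC[N+](CCCC)(CCCC)CCCC | intermediate
10 | tetrabutylammonium 2-(3,4-dihydroxyphenyl)-5,7-dihydroxy-4-oxo-4H-chromen-6-yl sulfate | O=c1cc(-c2ccc(O)c(O)c2)oc2cc(O)c(OS(=O)(=O)[O-])c(O)c12.CCCC[N+](CCCC)(CCCC)CCCC | intermediate
11 | 2-(3,4-dihydroxyphenyl)-5,7-dihydroxy-4-oxo-4H-chromen-6-yl hydrogen sulfate | O=c1cc(-c2ccc(O)c(O)c2)oc2cc(O)c(OS(=O)(=O)O)c(O)c12 | target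

## Step count and risks

Total step count: 5. Longest linear sequence: 5 (1 → 2 → 4 → 6 → 9 → 11); 7 is a purchased coupling partner.

The three steps most likely to fail are steps 2, 3 and 4, with step 4 the riskiest.

**Step 2 (Elbs oxidation).** Elbs oxidations give modest conversion, and the para position here is flanked by two benzyloxy groups. The fallback sets out from 2 and comes back at 4. Phenol 2 is oxidised with Fremy's salt (KH2PO4 buffer, acetone–water) to the para-quinone 2-acetyl-3,5-bis(benzyloxy)cyclohexa-2,5-diene-1,4-dione F1. This is reduced with aqueous Na2S2O4 to the hydroquinone 1-[2,4-bis(benzyloxy)-3,6-dihydroxyphenyl]ethan-1-one F2. Its non-chelated 3-OH is sulfated with SO3·pyridine in pyridine at rt (the OH hydrogen-bonded to the acetyl group does not react), and ion-pair extraction with Bu4NHSO4 gives 4.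

**Step 3 (chromone formation with the sulfate on board).** The amide acetal could alkylate the sulfate, or the acid step could cleave it. The fallback sets out from 4 and comes back at 6. Salt 4 undergoes Claisen formylation with ethyl formate and NaH in THF, conditions that are base-only and to which the sulfate salt is inert. Neutral quench and Bu4N+ re-pairing give the racemic lactol tetrabutylammonium 5,7-bis(benzyloxy)-2-hydroxy-4-oxo-3,4-dihydro-2H-chromen-6-yl sulfate F3. This is dehydrated in NaOAc-buffered AcOH at 50 °C to 6.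

**Step 4 (zincation and Negishi coupling of a sulfate salt).** Li/Zn sulfate salts may precipitate from THF, and zincation may be sluggish or go partly to C3 because of the peri 5-OBn/C4=O chelate. The fallback sets out from 6 and comes back at 9; it keeps the same C2-donor coupling but on a neutral substrate, with the sulfate put on afterwards.
- Salt 6 is desulfated with aq HCl in dioxane at 80 °C to 5,7-bis(benzyloxy)-6-hydroxy-4H-chromen-4-one F4.
- F4 is silylated (TBSCl, imidazole, DMF) to 5,7-bis(benzyloxy)-6-[(tert-butyldimethylsilyl)oxy]-4H-chromen-4-one F5.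
- F5 is zincated with TMPZnCl·LiCl in THF to 5,7-bis(benzyloxy)-6-[(tert-butyldimethylsilyl)oxy]-2-(chlorozincio)-4H-chromen-4-one F6.
- F6 is coupled with 7 (Pd(OAc)2/SPhos, 50 °C) to 5,7-bis(benzyloxy)-2-[3,4-bis(benzyloxy)phenyl]-6-[(tert-butyldimethylsilyl)oxy]-4H-chromen-4-one F7.
- TBAF in THF frees 5,7-bis(benzyloxy)-2-[3,4-bis(benzyloxy)phenyl]-6-hydroxy-4H-chromen-4-one F8.
- F8 is sulfated with SO3·pyridine in pyridine at 50 °C and extracted as the ion pair with Bu4NHSO4 to give 9.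

## Further compounds

F1 | step 2 | 2-acetyl-3,5-bis(benzyloxy)cyclohexa-2,5-diene-1,4-dione | CC(=O)C1=C(OCc2ccccc2)C(=O)C(OCc2ccccc2)=CC1=O
F2 | step 2 | 1-[2,4-bis(benzyloxy)-3,6-dihydroxyphenyl]ethan-1-one | CC(=O)c1c(O)cc(OCc2ccccc2)c(O)c1OCc1ccccc1
F3 | step 3 | tetrabutylammonium 5,7-bis(benzyloxy)-2-hydroxy-4-oxo-3,4-dihydro-2H-chromen-6-yl sulfate (racemic lactol) | O=C1CC(O)Oc2cc(OCc3ccccc3)c(OS(=O)(=O)[O-])c(OCc3ccccc3)c12.CCCC[N+](CCCC)(CCCC)CCCC
F4 | step 4 | 5,7-bis(benzyloxy)-6-hydroxy-4H-chromen-4-one | O=c1ccoc2cc(OCc3ccccc3)c(O)c(OCc3ccccc3)c12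
F5 | step 4 | 5,7-bis(benzyloxy)-6-[(tert-butyldimethylsilyl)oxy]-4H-chromen-4-one | O=c1ccoc2cc(OCc3ccccc3)c(O[Si](C)(C)C(C)(C)C)c(OCc3ccccc3)c12
F6 | step 4 | 5,7-bis(benzyloxy)-6-[(tert-butyldimethylsilyl)oxy]-2-(chlorozincio)-4H-chromen-4-one | Cl[Zn]c1cc(=O)c2c(OCc3ccccc3)c(O[Si](C)(C)C(C)(C)C)c(OCc3ccccc3)cc2o1
F7 | step 4 | 5,7-bis(benzyloxy)-2-[3,4-bis(benzyloxy)phenyl]-6-[(tert-butyldimethylsilyl)oxy]-4H-chromen-4-one | O=c1cc(-c2ccc(OCc3ccccc3)c(OCc3ccccc3)c2)oc2cc(OCc3ccccc3)c(O[Si](C)(C)C(C)(C)C)c(OCc3ccccc3)c12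
F8 | step 4 | 5,7-bis(benzyloxy)-2-[3,4-bis(benzyloxy)phenyl]-6-hydroxy-4H-chromen-4-one | O=c1cc(-c2ccc(OCc3ccccc3)c(OCc3ccccc3)c2)oc2cc(OCc3ccccc3)c(O)c(OCc3ccccc3)c12
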